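## Retrosynthetic overview
1. Caespitol (15) ⇐ acetate 14 ⇐ 13. The diequatorial C5'–Br/C4'–Cl pair is not made by adding BrCl to the alkene. It comes from a trans‑diaxial tertiary bromide/secondary alcohol by a stereospecific 1,2‑bromine shift with chloride capture.
2. 13 ⇐ 12 with HBr. The bromo‑THP is not made by bromoetherification. A THF carbinol is ring‑expanded through a bicyclic oxonium ion (C10–O → C10–Br), and the ring epoxide opens diaxially in the same step.
3. 12 ⇐ 10. One double Shi epoxidation sets the oxygen stereochemistry at C10, C4' and C5' with a single catalyst. C10 is then inverted twice (chain) and C5' once (ring), which gives the two C–Br centres their different configurations.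
4. 10 ⇐ 3. C8 is set by Brown allylation, C7 by matched Sharpless epoxidation and hydride opening, and the prenyl end by cross‑metathesis.
5. 3 ⇐ (S)‑limonene (1). Ring order: cyclohexane (chiral pool, C1') → THF → THP.

Assumption: the SMILES corresponds to 7R,8R,10R,1'S,4'S,5'S. I use bisabolane numbering throughout: ring C1'–C6' with C4' bearing CH3, chain C7–C11, and C14 as the methyl on C7. In the chair, the side chain, Br and Cl on the cyclohexane are all equatorial.

## Route

**Step 1**
Reactants: 1, (S)‑(–)‑limonene
Product: 2, 2‑[(1S)‑4‑methylcyclohex‑3‑en‑1‑yl]prop‑2‑en‑1‑ol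
Conditions: n‑BuLi, TMEDA, rt; B(OMe)3, –78 °C → rt; H2O2, aq NaOH, 0 °C
Reagents that add atoms: hydrogen peroxide, OO
Why: Allylic lithiation with n‑BuLi·TMEDA takes place at the isopropenyl methyl and gives a symmetrical 2‑substituted allyl anion, and borylation/oxidation converts this to the allylic alcohol without touching C1'.

**Step 2**
Reactants: 2
Product: 3, 2‑[(1S)‑4‑methylcyclohex‑3‑en‑1‑yl]prop‑2‑enal
Conditions: MnO2, CH2Cl2, rt
Reagents that add atoms: none
Why: MnO2 oxidation is selective for allylic alcohols, and no stereocentre is affected.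

**Step 3**
Reactants: 3; 4, allylmagnesium bromide (converted in situ to (+)‑Ipc2B(allyl) with (+)‑Ipc2BOMe from the (–)‑α‑pinene series)
Product: 5, (3R)‑2‑[(1S)‑4‑methylcyclohex‑3‑en‑1‑yl]hexa‑1,5‑dien‑3‑ol (8R)
Conditions: (+)‑Ipc2BOMe, allylMgBr, Et2O; then 3, –78 °C; NaOH, H2O2
Reagents that add atoms: allylmagnesium bromide, C=CC[Mg]Br, delivered as B‑allyldiisopinocampheylborane, C=CCB(C1CC2CC(C1C)C2(C)C)C1CC2CC(C1C)C2(C)C
Why: In this Brown asymmetric allylboration the chair Zimmerman–Traxler transition state under reagent control sets C8 = R, because this borane enantiomer gives R carbinols from 2‑substituted enals.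

**Step 4**
Reactants: 5
Product: 6, (1R)‑1‑{(2S)‑2‑[(1S)‑4‑methylcyclohex‑3‑en‑1‑yl]oxiran‑2‑yl}but‑3‑en‑1‑ol
Conditions: Ti(OiPr)4, D‑(–)‑DIPT, t‑BuOOH, 4 Å MS, CH2Cl2, –20 °C
Reagents that add atoms: tert‑butyl hydroperoxide, CC(C)(C)OO
Why: This is a matched Sharpless asymmetric epoxidation in which only the allylic alkene reacts, and C7 is set because the D‑tartrate face preference and the erythro preference of the 8R carbinol (A1,2 strain with the geminal ring substituent) point the same way.

**Step 5**
Reactants: 6
Product: 7, (2R,3R)‑2‑[(1S)‑4‑methylcyclohex‑3‑en‑1‑yl]hex‑5‑ene‑2,3‑diol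
Conditions: LiAlH4, THF, 0 °C → rt
Reagents that add atoms: none
Why: Hydride opens the 2,2‑disubstituted epoxide by SN2 at its unhindered CH2 terminus, which turns C14 into the methyl group and leaves the C7–O bond and its configuration intact.

**Step 6**
Reactants: 7; 8, 2‑methyl‑2‑butene
Product: 9, (2R,3R)‑6‑methyl‑2‑[(1S)‑4‑methylcyclohex‑3‑en‑1‑yl]hept‑5‑ene‑2,3‑diol (the 8R‑hydroxy derivative of (–)‑α‑bisabolol)
Conditions: Grubbs II (3 mol %), 2‑methyl‑2‑butene (excess), CH2Cl2, 40 °C
Reagents that add atoms: 2‑methyl‑2‑butene, CC=C(C)C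
Why: Olefin cross‑metathesis converts the terminal (type I) alkene into the prenyl group, and the trisubstituted ring alkene is inert.

**Step 7**
Reactants: 9
Product: 10, the C8 acetate of 9 (tertiary C7–OH free)
Conditions: Ac2O, pyridine, DMAP (cat.), CH2Cl2, 0 °C → rt
Reagents that add atoms: acetic anhydride, CC(=O)OC(C)=O
Why: Acylation is selective for the secondary alcohol over the tertiary one, and the ester keeps O8 out of steps 8–10 and inductively disfavours ionisation at C7.

**Step 8**
Reactants: 10
Product: 12, (2R,3R,5S)‑5‑(2‑hydroxypropan‑2‑yl)‑2‑methyl‑2‑[(1R,3S,6S)‑6‑methyl‑7‑oxabicyclo[4.1.0]heptan‑3‑yl]oxolan‑3‑yl acetate, formed via bis‑epoxide 11 (10R; 4'S,5'R), which is not isolated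
Conditions: D‑fructose‑derived Shi ketone (0.6 equiv), Oxone, K2CO3, Bu4NHSO4, MeCN–DMM/aq borate–EDTA, 0 °C; then PPTS (cat.), CH2Cl2, 0 °C
Reagents that add atoms: Oxone (KHSO5), OOS(=O)(=O)[O-].[K+]
Why: In this Shi asymmetric epoxidation of both trisubstituted alkenes the spiro transition state gives R at each CH carbon (10R in the chain, and the 4'S,5'R "cis‑limonene‑oxide type" epoxide on the ring), and the C7–OH then opens the chain epoxide 5‑exo‑tet at C10 with inversion (10S).

**Step 9**
Reactants: 12
Product: 13, (2R,3R,5R)‑5‑bromo‑2‑[(1S,3R,4R)‑4‑bromo‑3‑hydroxy‑4‑methylcyclohexyl]‑2,6,6‑trimethyloxan‑3‑yl acetate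
Conditions: anhydrous HBr (about 5 equiv), Bu4NBr, CH2Cl2, –40 → 0 °C
Reagents that add atoms: hydrogen bromide, Br
Why: Proposed new method: HBr first opens the ring epoxide in the matched Markovnikov/trans‑diaxial (Fürst–Plattner) sense (Br⁻ at C4', C5'–O retained) and then ionises the tertiary C11–OH with ring‑oxygen participation to a 1‑oxoniabicyclo[3.1.0]hexane; bromide capture at C11 and E1 loss to the isopropenyl ether are both reversible in HBr, whereas SN2 attack at C10 breaks C10–O with inversion and gives the non‑ionising secondary bromide of the six‑membered ring, so C10 runs epoxide R → THF S → bromide R; the closest known reaction types are the expansion of 2‑(1‑sulfonyloxyalkyl)tetrahydrofurans to 3‑substituted tetrahydropyrans and the prolinol → 3‑halopiperidine aziridinium expansion.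

**Step 10**
Reactants: 13
Product: 14, caespitol acetate, (2R,3R,5R)‑5‑bromo‑2‑[(1S,3S,4S)‑3‑bromo‑4‑chloro‑4‑methylcyclohexyl]‑2,6,6‑trimethyloxan‑3‑yl acetate
Conditions: SOCl2, pyridine, Bu4NCl, CH2Cl2, –20 °C → rt; then toluene, 100 °C
Reagents that add atoms: thionyl chloride, O=S(Cl)Cl
Why: Proposed new method: the chlorosulfite of the axial C5'–OH is expelled by the antiperiplanar axial C4'–Br (inversion at C5'), giving a single bromonium ion on the face cis to the side chain, and chloride opens it at tertiary C4' from the opposite face (inversion at C4') to the diequatorial 5'S‑Br/4'S‑Cl pair; any capture at C5' gives the diaxial 4'‑Br/5'‑Cl isomer, which on heating undergoes the diaxial → diequatorial (dyotropic) vicinal‑dihalide interchange to the same product; the closest known reaction types are neighbouring‑bromine participation in the deoxyhalogenation of trans‑bromohydrins and the mutarotation of trans‑diaxial steroidal dihalides.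

**Step 11**
Reactants: 14
Product: 15, caespitol
Conditions: DIBAL‑H (2.5 equiv), CH2Cl2, –78 °C
Reagents that add atoms: none
Why: Reductive ester cleavage at low temperature leaves the alkyl halides and all six stereocentres untouched.

## Compound list
1 | (S)‑(–)‑limonene | CC(=C)[C@H]1CCC(C)=CC1 | starting material
2 | (S)‑p‑mentha‑1,8‑dien‑10‑ol | OCC(=C)[C@H]1CCC(C)=CC1 | intermediate
3 | (S)‑p‑mentha‑1,8‑dien‑10‑al | O=CC(=C)[C@H]1CCC(C)=CC1 | intermediate
4 | allylmagnesium bromide | C=CC[Mg]Br | starting material
5 | (8R)‑allyl carbinol | C=CC[C@@H](O)C(=C)[C@H]1CCC(C)=CC1 | intermediate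
6 | erythro epoxy alcohol | C=CC[C@@H](O)[C@@]1(CO1)[C@H]2CCC(C)=CC2 | intermediate
7 | (7R,8R)‑diol, allyl stage | C=CC[C@@H](O)[C@](C)(O)[C@H]1CCC(C)=CC1 | intermediate
8 | 2‑methyl‑2‑butene | CC=C(C)C | starting material
9 | (8R)‑8‑hydroxy‑α‑bisabolol | CC(C)=CC[C@@H](O)[C@](C)(O)[C@H]1CCC(C)=CC1 | intermediate
10 | 8‑O‑acetate of 9 | CC(C)=CC[C@@H](OC(C)=O)[C@](C)(O)[C@H]1CCC(C)=CC1 | intermediate
11 | bis‑epoxide (10R; 4'S,5'R), not isolated | CC1(C)O[C@@H]1C[C@@H](OC(C)=O)[C@](C)(O)[C@H]2CC[C@]3(C)O[C@@H]3C2 | intermediate
12 | THF carbinol / ring epoxide | CC(C)(O)[C@@H]1C[C@@H](OC(C)=O)[C@](C)(O1)[C@H]2CC[C@]3(C)O[C@@H]3C2 | intermediate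
13 | bromo‑THP / diaxial 4'‑Br,5'‑OH | CC1(C)O[C@](C)([C@H]2CC[C@@](C)(Br)[C@H](O)C2)[C@H](OC(C)=O)C[C@H]1Br | intermediate
14 | caespitol acetate | CC1(C)O[C@](C)([C@H]2CC[C@](C)(Cl)[C@@H](Br)C2)[C@H](OC(C)=O)C[C@H]1Br | intermediate
15 | caespitol | CC1(C)O[C@](C)([C@H]2CC[C@](C)(Cl)[C@@H](Br)C2)[C@H](O)C[C@H]1Br | target

## Summary
Total step count: 11. Longest linear sequence: 11 (from (S)‑limonene).

Steps most likely to fail:
1. **Step 9, THF → THP oxonium expansion.**
   - Risk: the reaction may stop at the tertiary‑bromide THF, or a 1,2‑hydride shift from C10 may drain material to an oxocarbenium ion.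
   - Fallback: give up the oxonium relay.
     1. Epoxidise only the side chain of 10 with the enantiomeric (L‑series) Shi ketone to the 10S epoxide.
     2. Open it at C10 with Li2NiBr4 (SN2) to the 10R bromohydrin.
     3. Ionise the tertiary C11–OH in HFIP so that the configurationally fixed bromonium ion is trapped by C7–OH.
     4. Treat the ring afterwards with the D‑Shi ketone, then carry out steps 9 (ring part) and 10.
2. **Step 10, 1,2‑bromine shift with chloride capture.**
   - Risk: elimination, or an iso (4'‑Br/5'‑Cl) product that does not equilibrate.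
   - Fallback: make C5'–Br by substitution instead of migration.
     1. Hydrolyse the ring epoxide to the trans‑diaxial (4'R,5'R) diol.
     2. Form the cyclic sulfate and open it with LiBr at C5' (SN2, Br cis to the side chain).
     3. Replace the tertiary sulfate/alcohol with chloride under SN1 conditions. The cation then arises at C4' itself, and the neighbouring Br blocks the upper face.
3. **Step 8, catalyst control on the ring alkene and survival of the ring epoxide.**
   - Risk: modest ring d.r. or acid lability.
   - Fallback: remove the need for face control.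
     1. Epoxidise the ring with mCPBA at the allyl stage (the acetate of 7), where it is the only electron‑rich alkene.
     2. Hydrolyse the epoxide mixture. Both epoxides open trans‑diaxially to the same (4'R,5'R) diol.
     3. Convert its tertiary OH to the axial bromide with HBr, which gives the same ring motif as in 13.
     4. Install the prenyl group and epoxidise the chain alone afterwards.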